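**Plan**
1. Locants follow the target (quinoline numbering; ring A = pyridine ring N1–C8a, ring B = carbocycle C4a–C8a). The last cuts are N1–O (peracid) and C5–H (asymmetric hydrogenation of a C5=C6 alkene).
2. The alkene comes from a β-hydroxy acid by joint loss of the C5 hydroxyl and the C6 carboxyl; ring B of that hydroxy acid is cut at C5–C6 and C7–C8.
3. Enabling feature: ring A carries C5 and C8 on its adjacent atoms C4a and C8a. With C5 as a ketone carbonyl and C8 as a methyl group, light turns this ortho-methyl ketone into the hydroxy-ortho-quinodimethane C8=C8a–C4a=C5(OH), a diene that takes up methyl acrylate (an ethylene equivalent) as C6–C7.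
4. Forward: 3,4-dimethoxy-2-methylpyridine → C6 methylation → C5 bromination → acylation with the Weinreb amide of 6-phenylhexanoic acid (chain complete) → photochemical closure of ring B → excision of OH/CO2H → hydrogenation → N-oxide.
5. Stereochemistry: the only stereocentre, (R)-C5, is set by iridium-catalysed asymmetric hydrogenation of the C5=C6 alkene (step 8); the two racemic centres made in the key step are erased in step 7.

Key step: step 5

Assumption: 3,4-dimethoxy-2-methylpyridine (4) is taken as a catalogue compound (free base of the bulk pantoprazole N-oxide intermediate).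

**Step 1**
Reactants: 1 6-phenylhexanoic acid
Product: 3 N-methoxy-N-methyl-6-phenylhexanamide, via 1-(6-phenylhexanoyl)imidazole 2 (not isolated)
Conditions: CDI (1.1 equiv), CH2Cl2, 20 °C, 1 h; then MeNH(OMe)·HCl (1.2 equiv), 20 °C
Reagents that add atoms: N,O-dimethylhydroxylamine hydrochloride, CNOC.Cl
Why: Acyl imidazolide formation followed by aminolysis is the standard Weinreb amide synthesis; the first imidazole released takes up the HCl of the amine salt.

**Step 2**
Reactants: 4 3,4-dimethoxy-2-methylpyridine
Product: 5 3,4-dimethoxy-2,6-dimethylpyridine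
Conditions: DMSO, H2SO4 (1.2 equiv), FeSO4·7H2O (0.3 equiv), 30% H2O2 (3 equiv, slow addition), 15–25 °C
Reagents that add atoms: dimethyl sulfoxide, CS(C)=O
Why: Minisci methylation: hydroxyl radical from H2O2/FeSO4 fragments DMSO to a methyl radical, which adds to the protonated pyridine at C6, the only free position α or γ to nitrogen (C2 and C4 are blocked, β-C5 is not attacked), so a single methylation product should form.

**Step 3**
Reactants: 5 3,4-dimethoxy-2,6-dimethylpyridine
Product: 6 3-bromo-4,5-dimethoxy-2,6-dimethylpyridine
Conditions: NBS (1.05 equiv), MeCN, 20 → 50 °C, dark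
Reagents that add atoms: N-bromosuccinimide, O=C1CCC(=O)N1Br
Why: Electrophilic aromatic bromination can only go to the single unsubstituted ring carbon, which is β to nitrogen and ortho to a methoxy group; dark, ionic conditions should suppress radical bromination of the methyl groups.

**Step 4**
Reactants: 6 3-bromo-4,5-dimethoxy-2,6-dimethylpyridine; 3 N-methoxy-N-methyl-6-phenylhexanamide
Product: 9 1-(4,5-dimethoxy-2,6-dimethylpyridin-3-yl)-6-phenylhexan-1-one, via pyridylmagnesium chloride 7 (not isolated), via chloromagnesium hemiaminal 8 (not isolated)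
Conditions: i-PrMgCl·LiCl (1.1 equiv), THF, 0 → 25 °C; then 3 (1.1 equiv), 0 → 25 °C; aq. NH4Cl
Reagents that add atoms: none
Why: Bromine–magnesium exchange with the turbo-Grignard reagent followed by Weinreb ketone synthesis; the N,O-chelated tetrahedral adduct 8 stops the addition at the ketone stage, and the arylmagnesium species is too weakly basic to metalate the two picolyl methyl groups.

**Step 5**
Reactants: 9 1-(4,5-dimethoxy-2,6-dimethylpyridin-3-yl)-6-phenylhexan-1-one; 10 methyl acrylate
Product: 12 methyl cis-5-hydroxy-3,4-dimethoxy-2-methyl-5-(5-phenylpentyl)-5,6,7,8-tetrahydroquinoline-6-carboxylate (racemic), via hydroxy-ortho-quinodimethane 11 (not isolated)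
Conditions: hν (365 nm LEDs, Pyrex), 10 (10 equiv), degassed toluene (0.02 M), 20 °C
Reagents that add atoms: none
Why: Excitation of the aryl ketone (n,π*) triggers a 1,5-hydrogen shift from the C8 methyl group through a six-membered transition state, and the resulting long-lived dienol 11 (C8=C8a–C4a=C5, OH turned away from C8) adds methyl acrylate in a thermal suprafacial [4+2] cycloaddition that forms C7–C8 and C5–C6 and restores the aromatic ring A. The closest known reaction type is the photoenolization/Diels–Alder reaction of ortho-methyl aryl ketones and aldehydes with acrylates. Ring B closes by an intermolecular [4+2] cycloaddition across the diene termini C8 and C5, giving the six-membered carbocycle with both new bonds in one operation. C5 and C6 arise racemic, with the relative configuration fixed by the dienol geometry and the endo transition state (hydroxyl cis to the ester); both centres are removed in step 7 and the final C5 configuration is set in step 8. The step needs site selectivity between the two methyl groups, secured because only the methyl ortho to the carbonyl can reach the carbonyl oxygen (the C2 methyl is para to the acyl group), and this benzylic transfer should outrun γ-hydrogen abstraction from the chain and hydrogen abstraction from the C4 methoxy group. It also needs the ortho regiochemistry (ester on C6, next to the C5 hydroxyl, as step 7 requires), secured by the donor-substituted diene, whose larger HOMO coefficient at C8 pairs with the β-carbon of the acrylate.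

**Step 6**
Reactants: 12 methyl cis-5-hydroxy-3,4-dimethoxy-2-methyl-5-(5-phenylpentyl)-5,6,7,8-tetrahydroquinoline-6-carboxylate
Product: 13 cis-5-hydroxy-3,4-dimethoxy-2-methyl-5-(5-phenylpentyl)-5,6,7,8-tetrahydroquinoline-6-carboxylic acid (racemic)
Conditions: LiOH·H2O (3 equiv), THF/MeOH/H2O, 0 → 25 °C; then aq. HCl to pH 5
Reagents that add atoms: lithium hydroxide monohydrate, [Li+].[OH-].O
Why: Saponification of an unhindered methyl ester; the low temperature should limit retro-aldol opening and C6 epimerisation, and both stereocentres disappear in the next step in any case.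

**Step 7**
Reactants: 13 cis-5-hydroxy-3,4-dimethoxy-2-methyl-5-(5-phenylpentyl)-5,6,7,8-tetrahydroquinoline-6-carboxylic acid
Product: 16 3,4-dimethoxy-2-methyl-5-(5-phenylpentyl)-7,8-dihydroquinoline, via mixed carboxylic sulfonic anhydride 14 (not isolated), via cis-fused β-lactone 15 (not isolated)
Conditions: PhSO2Cl (2 equiv), pyridine, 0 → 20 °C; then toluene, 100 °C
Reagents that add atoms: none
Why: β-Lactone olefination of a β-hydroxy acid: carboxyl activation lets the cis tertiary hydroxyl close the β-lactone, whose thermal [2+2] cycloreversion extrudes CO2 and places the alkene regiospecifically at C5=C6, so the photoenol hydroxyl and the dienophile carboxyl leave together.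

**Step 8**
Reactants: 16 3,4-dimethoxy-2-methyl-5-(5-phenylpentyl)-7,8-dihydroquinoline
Product: 17 (R)-3,4-dimethoxy-2-methyl-5-(5-phenylpentyl)-5,6,7,8-tetrahydroquinoline
Conditions: H2 (50 bar), [Ir(cod)((R)-tBu-PHOX)][B(C6H3-3,5-(CF3)2)4] (2 mol%), CH2Cl2, 25 °C
Reagents that add atoms: none
Why: Iridium N,P-ligand asymmetric hydrogenation of an unfunctionalised trisubstituted cyclic aryl alkene (the 4-alkyl-1,2-dihydronaphthalene class); hydrogen must be delivered to the Si face of C5 (priority C4a > C6 > chain carbon) to give (R), the (R)-ligand is proposed for this and its sense is to be confirmed in a test run (the antipode is equally available), and the ring nitrogen, flanked by the C2 methyl and C8, should not bind iridium.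

**Step 9**
Reactants: 17 (R)-3,4-dimethoxy-2-methyl-5-(5-phenylpentyl)-5,6,7,8-tetrahydroquinoline
Product: 18 (R)-3,4-dimethoxy-2-methyl-5-(5-phenylpentyl)-5,6,7,8-tetrahydroquinoline 1-oxide
Conditions: mCPBA (1.2 equiv), CH2Cl2, 0 → 20 °C
Reagents that add atoms: meta-chloroperoxybenzoic acid, O=C(OO)c1cccc(Cl)c1
Why: Peracid N-oxidation of an electron-rich pyridine; no other oxidisable group is present and the benzylic C5 stereocentre is not touched.

**Compound list**
1 | 6-phenylhexanoic acid | OC(=O)CCCCCc1ccccc1 | starting material
2 | 1-(6-phenylhexanoyl)imidazole | O=C(CCCCCc1ccccc1)n1ccnc1 | intermediate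
3 | N-methoxy-N-methyl-6-phenylhexanamide | CON(C)C(=O)CCCCCc1ccccc1 | intermediate
4 | 3,4-dimethoxy-2-methylpyridine | COc1ccnc(C)c1OC | starting material
5 | 3,4-dimethoxy-2,6-dimethylpyridine | COc1cc(C)nc(C)c1OC | intermediate
6 | 3-bromo-4,5-dimethoxy-2,6-dimethylpyridine | COc1c(Br)c(C)nc(C)c1OC | intermediate
7 | (4,5-dimethoxy-2,6-dimethylpyridin-3-yl)magnesium chloride (LiCl complex) | COc1c([Mg]Cl)c(C)nc(C)c1OC | intermediate
8 | chloromagnesium salt of the tetrahedral adduct of 7 and 3 (N,O-chelate) | COc1c(C(O[Mg]Cl)(CCCCCc2ccccc2)N(C)OC)c(C)nc(C)c1OC | intermediate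
9 | 1-(4,5-dimethoxy-2,6-dimethylpyridin-3-yl)-6-phenylhexan-1-one | COc1c(C(=O)CCCCCc2ccccc2)c(C)nc(C)c1OC | intermediate
10 | methyl acrylate | C=CC(=O)OC | starting material
11 | photodienol of 9: 1-(4,5-dimethoxy-6-methyl-2-methylidenepyridin-3(2H)-ylidene)-6-phenylhexan-1-ol, OH on the side of the C4 methoxy group | O/C(CCCCCc1ccccc1)=C2\C(OC)=C(OC)C(C)=NC2=C | intermediate
12 | methyl cis-5-hydroxy-3,4-dimethoxy-2-methyl-5-(5-phenylpentyl)-5,6,7,8-tetrahydroquinoline-6-carboxylate, racemic (5S*,6S*), one enantiomer drawn | COC(=O)[C@H]1CCc2nc(C)c(OC)c(OC)c2[C@]1(O)CCCCCc1ccccc1 | intermediate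
13 | cis-5-hydroxy-3,4-dimethoxy-2-methyl-5-(5-phenylpentyl)-5,6,7,8-tetrahydroquinoline-6-carboxylic acid, racemic, one enantiomer drawn | OC(=O)[C@H]1CCc2nc(C)c(OC)c(OC)c2[C@]1(O)CCCCCc1ccccc1 | intermediate
14 | mixed anhydride of 13 with benzenesulfonic acid, racemic | O=C(OS(=O)(=O)c1ccccc1)[C@H]1CCc2nc(C)c(OC)c(OC)c2[C@]1(O)CCCCCc1ccccc1 | intermediate
15 | cis-fused β-lactone of 13 (oxetan-2-one across C5–C6), racemic | O=C1O[C@]2(CCCCCc3ccccc3)c3c(OC)c(OC)c(C)nc3CC[C@H]12 | intermediate
16 | 3,4-dimethoxy-2-methyl-5-(5-phenylpentyl)-7,8-dihydroquinoline | COc1c(OC)c(C)nc2c1C(CCCCCc1ccccc1)=CCC2 | intermediate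
17 | (R)-3,4-dimethoxy-2-methyl-5-(5-phenylpentyl)-5,6,7,8-tetrahydroquinoline | COc1c(OC)c(C)nc2c1[C@H](CCCCCc1ccccc1)CCC2 | intermediate
18 | (R)-3,4-dimethoxy-2-methyl-5-(5-phenylpentyl)-5,6,7,8-tetrahydroquinoline 1-oxide | COc1c(OC)c(C)[n+]([O-])c2c1[C@H](CCCCCc1ccccc1)CCC2 | target

**Totals**
Total steps: 9. Longest linear sequence: 8 (steps 2–9, from 4 to 18); step 1 is a one-step side branch.

**Steps most likely to fail**

Step 5. The photodienol may not be intercepted: it can revert to the ketone or close to a cyclobutenol, the excited ketone can abstract a chain γ-hydrogen and fragment, or the acrylate can polymerise. The fallback builds ring B by an anionic annulation instead and sets out from bromide 6. Bromine–magnesium exchange as in step 4 (arylmagnesium 7) and trapping with methyl chloroformate would give methyl 4,5-dimethoxy-2,6-dimethylpyridine-3-carboxylate F1. Lateral deprotonation of the methyl group ortho to the ester with LDA (THF, −78 °C) and addition of methyl acrylate (Michael addition followed by Dieckmann closure, the Staunton–Weinreb type annulation) would give methyl 3,4-dimethoxy-2-methyl-5-oxo-5,6,7,8-tetrahydroquinoline-6-carboxylate F2. Krapcho dealkoxycarbonylation (LiCl, wet DMSO, 150 °C) would give 3,4-dimethoxy-2-methyl-7,8-dihydroquinolin-5(6H)-one F3, and KHMDS/PhNTf2 would give 3,4-dimethoxy-2-methyl-7,8-dihydroquinolin-5-yl trifluoromethanesulfonate F4. Negishi coupling of F4 with (5-phenylpentyl)zinc bromide F5 (from 1-bromo-5-phenylpentane and zinc dust, LiCl, THF) under Pd(dppf)Cl2 catalysis comes back to the route at alkene 16.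

Step 8. Facial discrimination may be poor at the peri-crowded trisubstituted alkene, or the catalyst may be slowed by nitrogen binding or by double-bond migration. The fallback replaces asymmetric induction by resolution and sets out from alkene 16. Non-selective hydrogenation (H2, Pd/C, EtOAc) would give racemic 3,4-dimethoxy-2-methyl-5-(5-phenylpentyl)-5,6,7,8-tetrahydroquinoline F6, and preparative chromatography on a chiral stationary phase (supercritical CO2/MeOH) would return the (R)-enantiomer, compound 17.

Step 2. Addition of the weakly nucleophilic methyl radical to the electron-rich pyridinium may be slow, with competing oxidative degradation of the ring. The fallback uses nucleophilic addition to the N-oxide instead and sets out from 4. mCPBA would give 3,4-dimethoxy-2-methylpyridine 1-oxide F7 (itself a catalogue compound). MeMgCl in THF should add at the free C6 position, and the adduct should open to the chloromagnesium salt of (3Z)-3,4-dimethoxyhepta-3,5-dien-2-one oxime F8. Heating with Ac2O at 120 °C should reclose and aromatise it with loss of acetic acid, coming back to the route at 5.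

**Further compounds**
F1 | step 5 | methyl 4,5-dimethoxy-2,6-dimethylpyridine-3-carboxylate | COC(=O)c1c(C)nc(C)c(OC)c1OC
F2 | step 5 | methyl 3,4-dimethoxy-2-methyl-5-oxo-5,6,7,8-tetrahydroquinoline-6-carboxylate (racemic, keto form drawn) | COC(=O)C1CCc2nc(C)c(OC)c(OC)c2C1=O
F3 | step 5 | 3,4-dimethoxy-2-methyl-7,8-dihydroquinolin-5(6H)-one | COc1c(OC)c(C)nc2c1C(=O)CCC2
F4 | step 5 | 3,4-dimethoxy-2-methyl-7,8-dihydroquinolin-5-yl trifluoromethanesulfonate | COc1c(OC)c(C)nc2c1C(OS(=O)(=O)C(F)(F)F)=CCC2
F5 | step 5 | (5-phenylpentyl)zinc bromide | Br[Zn]CCCCCc1ccccc1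
F6 | step 8 | racemic 3,4-dimethoxy-2-methyl-5-(5-phenylpentyl)-5,6,7,8-tetrahydroquinoline | COc1c(OC)c(C)nc2c1C(CCCCCc1ccccc1)CCC2
F7 | step 2 | 3,4-dimethoxy-2-methylpyridine 1-oxide | COc1cc[n+]([O-])c(C)c1OC
F8 | step 2 | chloromagnesium salt of (3Z)-3,4-dimethoxyhepta-3,5-dien-2-one oxime | CC=C/C(OC)=C(OC)\C(C)=NO[Mg]Cl
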